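**Retrosynthetic overview**
- Last bond made: the ArCH2–CH2Ar' bridge, cut between the two benzylic carbons. The chromene half is a 7-carbaldehyde used as its NH2-hydrazone (a benzylic carbanion equivalent). The phenol half is para-quinone methide, released from a 4-silyloxybenzyl bromide. Both carbons are electrophilic in their native form, and the free 4'-OH appears in the same event.
- C6–prenyl bond: ortho-C-alkylation of the sodium 5-phenoxide of the chromene aldehyde with prenyl bromide (C6 is its only free ortho carbon).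
- Pyran ring: amine-salt-mediated condensation and oxa-6π electrocyclisation of 3,5-dihydroxybenzaldehyde with prenal at the carbon between the two hydroxyls.
- Ring order: both benzene rings are bought; the 2H-pyran is the only ring formed and is closed first. No protecting group is carried on the main line.

Assumption: the target has no stereocentre and no stereogenic double bond (C3=C4 is in a ring; the prenyl alkene carries two methyls), so it is achiral and no stereocontrol is needed.

**Step 1**
Reactants: 1 3,5-dihydroxybenzaldehyde; 2 3-methylbut-2-enal (prenal)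
Product: 4 5-hydroxy-2,2-dimethyl-2H-chromene-7-carbaldehyde, via ortho-quinone methide 3 (not isolated)
Conditions: 2 (1.1 equiv), EDDA (20 mol %), xylene, reflux, 8 h
Reagents that add atoms: none
Why: Knoevenagel-type condensation of the prenal iminium at C4 of 1 (ortho to both OH groups and not crowded by CHO, as in chromene formation from 5-substituted resorcinols) gives dienone 3, which closes by oxa-6π electrocyclisation (formal [3+3] chromene annulation); no stereocentre is formed.

**Step 2**
Reactants: 4 5-hydroxy-2,2-dimethyl-2H-chromene-7-carbaldehyde; 5 1-bromo-3-methylbut-2-ene (prenyl bromide)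
Product: 7 5-hydroxy-2,2-dimethyl-6-(3-methylbut-2-en-1-yl)-2H-chromene-7-carbaldehyde, via sodium 7-formyl-2,2-dimethyl-2H-chromen-5-olate 6 (not isolated)
Conditions: NaH (1.05 equiv), toluene, 0 °C to rt; then 5 (1.2 equiv), rt to 40 °C, 16 h; aq NH4Cl
Reagents that add atoms: none
Why: ortho-selective C-alkylation of a phenoxide (C-prenylation): in a non-polar solvent the tight sodium phenoxide ion pair is alkylated at the ortho carbon rather than at oxygen or the para carbon C8, and C6 is the only free ortho position because C4a is substituted; the non-enolisable aldehyde is inert to NaH and no stereocentre is formed.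

**Step 3**
Reactants: 7 5-hydroxy-2,2-dimethyl-6-(3-methylbut-2-en-1-yl)-2H-chromene-7-carbaldehyde; 8 [4-(bromomethyl)phenoxy](tert-butyl)dimethylsilane
Product: 12 7-[2-(4-hydroxyphenyl)ethyl]-2,2-dimethyl-6-(3-methylbut-2-en-1-yl)-2H-chromen-5-ol, via chromene-7-carbaldehyde (E)-hydrazone 9 (not isolated), via para-quinone methide 10 (not isolated), via benzylic diazene adduct 11 (not isolated)
Conditions: N2H4·H2O (1.2 equiv), THF, rt, 1 h, Ar; then [Ru(p-cymene)Cl2]2 (2.5 mol %), dmpe (5 mol %), K3PO4 (2 equiv), CsF (3 equiv), 18-crown-6 (20 mol %), 8 (2 equiv, syringe pump, 6 h), THF, 45 °C; aq NH4Cl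
Reagents that add atoms: none
Why: Proposed new method: hydrazone carbonyl umpolung (Wolff–Kishner-type carbanion equivalent) in a 1,6-conjugate addition to a para-quinone methide; hydrazine turns the aldehyde carbon of 7 into the nucleophilic carbon of NH2-hydrazone 9, fluoride desilylates 8 and the phenoxide expels bromide (1,6-elimination) to give 10 at low stationary concentration, the Ru-bound deprotonated hydrazone attacks the exocyclic CH2 of 10 through carbon (driven by re-aromatisation) to give diazene 11, and base-induced loss of N2 followed by protonation leaves the CH2–CH2 bridge and the free phenol; N- and O-adducts of 10 can revert under base whereas N2 loss cannot, the closest known reaction type is the Ru(II)/bisphosphine-catalysed addition of N-unsubstituted aldehyde hydrazones as alkyl carbanion equivalents to carbonyls, Michael acceptors and 2,6-di-tert-butyl para-quinone methides, combined with fluoride-triggered 1,6-elimination of 4-silyloxybenzyl halides, and the transient stereocentre of 11 is lost so none remains.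

**Compound list**
1 | 3,5-dihydroxybenzaldehyde | O=Cc1cc(O)cc(O)c1 | starting material
2 | 3-methylbut-2-enal (prenal) | CC(C)=CC=O | starting material
3 | 5-hydroxy-4-(3-methylbut-2-en-1-ylidene)-3-oxocyclohexa-1,5-diene-1-carbaldehyde (ortho-quinone methide; not isolated; exocyclic C=C geometry undefined because the flanking O atoms exchange by tautomerism) | O=CC1=CC(=O)C(=CC=C(C)C)C(O)=C1 | intermediate
4 | 5-hydroxy-2,2-dimethyl-2H-chromene-7-carbaldehyde | O=Cc1cc2c(c(O)c1)C=CC(C)(C)O2 | intermediate
5 | 1-bromo-3-methylbut-2-ene (prenyl bromide) | CC(C)=CCBr | starting material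
6 | sodium 7-formyl-2,2-dimethyl-2H-chromen-5-olate (not isolated) | O=Cc1cc2c(c([O-])c1)C=CC(C)(C)O2.[Na+] | intermediate
7 | 5-hydroxy-2,2-dimethyl-6-(3-methylbut-2-en-1-yl)-2H-chromene-7-carbaldehyde | CC(C)=CCc1c(C=O)cc2c(c1O)C=CC(C)(C)O2 | intermediate
8 | [4-(bromomethyl)phenoxy](tert-butyl)dimethylsilane | CC(C)(C)[Si](C)(C)Oc1ccc(CBr)cc1 | starting material
9 | 7-[(E)-hydrazinylidenemethyl]-2,2-dimethyl-6-(3-methylbut-2-en-1-yl)-2H-chromen-5-ol (not isolated; N atoms from hydrazine) | CC(C)=CCc1c(/C=N/N)cc2c(c1O)C=CC(C)(C)O2 | intermediate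
10 | 4-methylidenecyclohexa-2,5-dien-1-one (para-quinone methide; not isolated) | C=C1C=CC(=O)C=C1 | intermediate
11 | 7-[1-diazenyl-2-(4-hydroxyphenyl)ethyl]-2,2-dimethyl-6-(3-methylbut-2-en-1-yl)-2H-chromen-5-ol (racemic, transient; not isolated) | CC(C)=CCc1c(C(Cc2ccc(O)cc2)N=N)cc2c(c1O)C=CC(C)(C)O2 | intermediate
12 | 7-[2-(4-hydroxyphenyl)ethyl]-2,2-dimethyl-6-(3-methylbut-2-en-1-yl)-2H-chromen-5-ol (achiral) | CC(C)=CCc1c(CCc2ccc(O)cc2)cc2c(c1O)C=CC(C)(C)O2 | target

**Step count and risks**
Total steps: 3. Longest linear sequence: 3 steps (1 → 4 → 7 → 12); 2, 5 and 8 are used as purchased.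

Most likely to fail, in order:

Step 3 is the least precedented. Quinone methide 10 can oligomerise or be trapped at nitrogen of 9 or at the phenoxide of 7, and 9 can form the azine or be reduced to the 7-methyl compound. The fallback sets out from 7 (and uses 8) and comes back at 12, keeping the same bond but making it by a lithiated dithiane alkylation. Aldehyde 7 is converted with propane-1,3-dithiol and MgBr2·OEt2 (Et2O, rt) into 7-(1,3-dithian-2-yl)-2,2-dimethyl-6-(3-methylbut-2-en-1-yl)-2H-chromen-5-ol F1. Its phenoxide/dithianyl dianion (n-BuLi, 2.2 equiv, THF, −30 °C) is alkylated at carbon with 8 to give 7-{2-[4-(tert-butyldimethylsilyloxy)benzyl]-1,3-dithian-2-yl}-2,2-dimethyl-6-(3-methylbut-2-en-1-yl)-2H-chromen-5-ol F2. Radical desulfurisation (Bu3SnH, AIBN, toluene, 100 °C), which spares both alkenes where Raney nickel would not, gives 7-{2-[4-(tert-butyldimethylsilyloxy)phenyl]ethyl}-2,2-dimethyl-6-(3-methylbut-2-en-1-yl)-2H-chromen-5-ol F3. TBAF (THF, 0 °C) then gives 12.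

Step 2 can give the O-prenyl ether, the C8 isomer or dialkylation in place of clean C6 alkylation. The fallback sets out from 4 and comes back at 7, delivering the prenyl group intramolecularly. Pd-catalysed O-allylation of 4 with tert-butyl 2-methylbut-3-en-2-yl carbonate (Pd(PPh3)4, THF, 0 °C) gives 2,2-dimethyl-5-[(2-methylbut-3-en-2-yl)oxy]-2H-chromene-7-carbaldehyde F4. Its aromatic Claisen rearrangement (toluene, 110 °C) can only end at C6, the one unsubstituted ortho carbon, and inverts the allyl unit to the linear prenyl group of 7.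

Step 1 can give the regioisomeric 7-hydroxy-5-carbaldehyde chromene (attack at C2 of 1) or a second annulation. The fallback sets out from 1 and comes back at 4, fixing the site by directed metalation. Acetalisation of 1 (ethylene glycol, cat. TsOH, toluene, Dean–Stark) gives 5-(1,3-dioxolan-2-yl)benzene-1,3-diol F5, and MOMCl/iPr2NEt (CH2Cl2) gives 2-[3,5-bis(methoxymethoxy)phenyl]-1,3-dioxolane F6. Lithiation between the two MOM ethers (n-BuLi, THF, 0 °C) and addition to 2 (−78 °C) gives racemic 1-[4-(1,3-dioxolan-2-yl)-2,6-bis(methoxymethoxy)phenyl]-3-methylbut-2-en-1-ol F7. HCl in MeOH (40 °C) removes both MOM groups and the acetal and dehydrates the carbinol through 3 to 4.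

**Further compounds**
F1 | step 3 | 7-(1,3-dithian-2-yl)-2,2-dimethyl-6-(3-methylbut-2-en-1-yl)-2H-chromen-5-ol | CC(C)=CCc1c(C2SCCCS2)cc2c(c1O)C=CC(C)(C)O2
F2 | step 3 | 7-{2-[4-(tert-butyldimethylsilyloxy)benzyl]-1,3-dithian-2-yl}-2,2-dimethyl-6-(3-methylbut-2-en-1-yl)-2H-chromen-5-ol | CC(C)=CCc1c(C2(Cc3ccc(O[Si](C)(C)C(C)(C)C)cc3)SCCCS2)cc2c(c1O)C=CC(C)(C)O2
F3 | step 3 | 7-{2-[4-(tert-butyldimethylsilyloxy)phenyl]ethyl}-2,2-dimethyl-6-(3-methylbut-2-en-1-yl)-2H-chromen-5-ol | CC(C)=CCc1c(CCc2ccc(O[Si](C)(C)C(C)(C)C)cc2)cc2c(c1O)C=CC(C)(C)O2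
F4 | step 2 | 2,2-dimethyl-5-[(2-methylbut-3-en-2-yl)oxy]-2H-chromene-7-carbaldehyde | O=Cc1cc2c(c(OC(C)(C)C=C)c1)C=CC(C)(C)O2
F5 | step 1 | 5-(1,3-dioxolan-2-yl)benzene-1,3-diol | Oc1cc(O)cc(c1)C1OCCO1
F6 | step 1 | 2-[3,5-bis(methoxymethoxy)phenyl]-1,3-dioxolane | COCOc1cc(cc(OCOC)c1)C1OCCO1
F7 | step 1 | 1-[4-(1,3-dioxolan-2-yl)-2,6-bis(methoxymethoxy)phenyl]-3-methylbut-2-en-1-ol (racemic) | COCOc1cc(cc(OCOC)c1C(O)C=C(C)C)C1OCCO1
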